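**Strategy.** The five-carbon bridge C1'–C4' with its C3' methyl, lying between the hydroquinone ring (the only ring, bought as an arene) and carbinol C5', is an intact isoprene unit, and C5'–C16' is farnesal. Everything therefore rests on one enantioselective nickel-catalysed three-component coupling that stitches isoprene between an arylboronic acid and (2E,6E)-farnesal. It forms the aryl–C1' and C4'–C5' bonds, the 2'E trisubstituted alkene and the 5'S carbinol in a single operation and closes no ring. Its precursors are farnesal (one oxidation from farnesol), isoprene and a bis-silylated 2-borono-6-methylhydroquinone (three operations from 2-bromo-6-methylphenol); fluoride desilylation finishes the synthesis.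

Key step: step 5

Assumption: L* in step 5 is a bulky C2-symmetric chiral N-heterocyclic carbene (N-aryl groups carrying 1-arylethyl stereocentres in both ortho positions), used as the free carbene in the antipode that favours Si-face addition to farnesal (5'S); chain atoms are numbered C1' (benzylic CH2) to C16'.

Step 1
Reactants: 1 (2E,6E)-farnesol
Product: 2 (2E,6E)-farnesal
Conditions: activated MnO2 (15 equiv), hexane, rt
Reagents that add atoms: none
Why: Allylic oxidation with MnO2 takes place on the oxide surface at the allylic carbinol only, so the enal should form without touching the two isolated trisubstituted alkenes and without scrambling the 2E geometry.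

Step 2
Reactants: 3 2-bromo-6-methylphenol
Product: 5 2-bromo-6-methylbenzene-1,4-diol, via bromoquinone 4 (not isolated)
Conditions: (KSO3)2NO (2.5 equiv), KH2PO4 buffer, H2O/acetone, 0 °C to rt; extract into EtOAc, then shake with aq Na2S2O4 under Ar
Reagents that add atoms: dipotassium nitrosodisulfonate (KSO3)2NO, [O]N(S(=O)(=O)[O-])S(=O)(=O)[O-].[K+].[K+]
Why: In a Teuber oxidation two equivalents of the nitrosodisulfonate radical convert a 2,6-disubstituted phenol into the para-quinone at its only free para position, which fixes the 1,4-dioxygen pattern without ambiguity, and dithionite reduction of the unpurified quinone should then give the hydroquinone.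

Step 3
Reactants: 5 2-bromo-6-methylbenzene-1,4-diol
Product: 6 1-bromo-2,5-bis(tert-butyldimethylsilyloxy)-3-methylbenzene
Conditions: TBSOTf (2.4 equiv), 2,6-lutidine (3 equiv), CH2Cl2, 0 °C to rt, Ar
Reagents that add atoms: tert-butyldimethylsilyl triflate (TBSOTf), CC(C)(C)[Si](C)(C)OS(=O)(=O)C(F)(F)F
Why: O-Silylation with a silyl triflate and a hindered pyridine base is fast enough to cap also the hydroxyl flanked by bromine and methyl, and the two aryl silyl ethers block phenoxide formation, quinone formation and catalyst poisoning in the steps ahead while remaining removable without acid.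

Step 4
Reactants: 6 1-bromo-2,5-bis(tert-butyldimethylsilyloxy)-3-methylbenzene
Product: 9 [2,5-bis(tert-butyldimethylsilyloxy)-3-methylphenyl]boronic acid, via aryllithium 7 (not isolated), via lithium aryltriisopropoxyborate 8 (not isolated)
Conditions: B(OiPr)3 (1.5 equiv) premixed with 6, n-BuLi (1.1 equiv) added slowly, THF/toluene, −78 °C; then 1 M aq HCl to pH 6, 0 °C
Reagents that add atoms: triisopropyl borate, CC(C)OB(OC(C)C)OC(C)C; water, O
Why: Bromine–lithium exchange is faster than attack of n-BuLi on the hindered borate, so in this in situ quench borylation the aryllithium is trapped as the ate complex before its ortho silyl group can migrate from oxygen to carbon (retro-Brook shift), and mild hydrolysis should release the boronic acid with both silyl ethers intact.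

Step 5
Reactants: 2 (2E,6E)-farnesal; 9 [2,5-bis(tert-butyldimethylsilyloxy)-3-methylphenyl]boronic acid; 10 isoprene
Product: 12 (2E,5S,6E,10E)-1-[2,5-bis(tert-butyldimethylsilyloxy)-3-methylphenyl]-3,7,11,15-tetramethylhexadeca-2,6,10,14-tetraen-5-ol, via borate monoester 11 (not isolated)
Conditions: Ni(cod)2 (10 mol %), L* (10 mol %), 10 (5 equiv), 9 (1.5 equiv), toluene, 25–40 °C, sealed vessel, Ar, no added base; then pH 7 buffer
Reagents that add atoms: none
Why: Proposed new method: zerovalent nickel carrying the chiral carbene should bind isoprene and the farnesal carbonyl and undergo oxidative cyclisation, joining the isoprene CH2 next to the methyl-bearing carbon to the carbonyl carbon (C4'–C5') to give an η3-allyl oxanickelacycle, whose Ni–O bond then engages the boronic acid without base so that the aryl group passes to nickel and reductive elimination at the unsubstituted allyl terminus forms the aryl–C1' bond and releases borate 11, hydrolysed on work-up. The closest known reaction type is the nickel-catalysed 1,4-three-component connection of a 1,3-diene, an aldehyde and an aryl donor (diarylzinc or arylboron), which with isoprene gives racemic (E)-3-methyl-5-aryl-3-penten-1-ols, together with chiral-carbene nickel-catalysed enantioselective reductive diene–aldehyde and alkyne–aldehyde couplings that begin with the same oxidative cyclisation; merging the two is the new element. No ring is closed, since the coupling is acyclic and the arene arrives intact in 9. The single stereocentre C5' is controlled by the chiral carbene, whose bulky N-aryl groups should leave only the Si face of the enal carbonyl open to C–C bond formation, which corresponds to 5'S. Regioselectivity (carbonyl at C4', aryl at C1', 1,4 over 1,2) should follow from the polarisation of isoprene and from the C3' methyl, which makes the internal allyl terminus fully substituted and steers reductive elimination to the CH2 terminus, while the 2'E geometry should follow from anti-to-syn equilibration of the opened allylnickel, which places the larger CH2CH(OB)R arm syn. Chemoselectivity is helped by the β,β-disubstituted enal (which resists conjugate arylation and coupling through its C=C), by the weak binding of the remote trisubstituted alkenes, by the absence of uncatalysed aryl transfer from boron to the aldehyde and by the single ortho substituent on the aryl donor.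

Step 6
Reactants: 12 (2E,5S,6E,10E)-1-[2,5-bis(tert-butyldimethylsilyloxy)-3-methylphenyl]-3,7,11,15-tetramethylhexadeca-2,6,10,14-tetraen-5-ol
Product: 13 2-[(2E,5S,6E,10E)-5-hydroxy-3,7,11,15-tetramethylhexadeca-2,6,10,14-tetraen-1-yl]-6-methylbenzene-1,4-diol (target CNP0314458.1)
Conditions: Bu4NF (3 equiv), AcOH (3 equiv), degassed THF, 0 °C, Ar; degassed pH 7 buffer work-up
Reagents that add atoms: none
Why: Fluoride-mediated desilylation cleaves both aryl silyl ethers through pentacoordinate silicon while acetic acid protonates each phenoxide as it forms, so the hydroquinone should be released without oxidation to the quinone and without acid strong enough to ionise the allylic alcohol or close a chroman onto the 2' alkene, leaving C5' and all four alkenes untouched.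

**Compound list**

1 | (2E,6E)-farnesol | CC(C)=CCC/C(C)=C/CC/C(C)=C/CO | starting material
2 | (2E,6E)-farnesal | CC(C)=CCC/C(C)=C/CC/C(C)=C/C=O | intermediate
3 | 2-bromo-6-methylphenol | Cc1cccc(Br)c1O | starting material
4 | 2-bromo-6-methyl-1,4-benzoquinone | CC1=CC(=O)C=C(Br)C1=O | intermediate
5 | 2-bromo-6-methylbenzene-1,4-diol (2-bromo-6-methylhydroquinone) | Cc1cc(O)cc(Br)c1O | intermediate
6 | 1-bromo-2,5-bis(tert-butyldimethylsilyloxy)-3-methylbenzene | Cc1cc(O[Si](C)(C)C(C)(C)C)cc(Br)c1O[Si](C)(C)C(C)(C)C | intermediate
7 | [2,5-bis(tert-butyldimethylsilyloxy)-3-methylphenyl]lithium | Cc1cc(O[Si](C)(C)C(C)(C)C)cc([Li])c1O[Si](C)(C)C(C)(C)C | intermediate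
8 | lithium [2,5-bis(tert-butyldimethylsilyloxy)-3-methylphenyl]triisopropoxyborate | [Li+].Cc1cc(O[Si](C)(C)C(C)(C)C)cc([B-](OC(C)C)(OC(C)C)OC(C)C)c1O[Si](C)(C)C(C)(C)C | intermediate
9 | [2,5-bis(tert-butyldimethylsilyloxy)-3-methylphenyl]boronic acid | Cc1cc(O[Si](C)(C)C(C)(C)C)cc(B(O)O)c1O[Si](C)(C)C(C)(C)C | intermediate
10 | isoprene (2-methylbuta-1,3-diene) | C=CC(C)=C | starting material
11 | O-dihydroxyboryl (borate monoester) derivative of 12 at the C5' oxygen, 5'S | CC(C)=CCC/C(C)=C/CC/C(C)=C/[C@@H](OB(O)O)C/C(C)=C/Cc1cc(O[Si](C)(C)C(C)(C)C)cc(C)c1O[Si](C)(C)C(C)(C)C | intermediate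
12 | (2E,5S,6E,10E)-1-[2,5-bis(tert-butyldimethylsilyloxy)-3-methylphenyl]-3,7,11,15-tetramethylhexadeca-2,6,10,14-tetraen-5-ol | CC(C)=CCC/C(C)=C/CC/C(C)=C/[C@@H](O)C/C(C)=C/Cc1cc(O[Si](C)(C)C(C)(C)C)cc(C)c1O[Si](C)(C)C(C)(C)C | intermediate
13 | 2-[(2E,5S,6E,10E)-5-hydroxy-3,7,11,15-tetramethylhexadeca-2,6,10,14-tetraen-1-yl]-6-methylbenzene-1,4-diol | CC(C)=CCC/C(C)=C/CC/C(C)=C/[C@@H](O)C/C(C)=C/Cc1cc(O)cc(C)c1O | target

**Step count.** Total: 6 steps. Longest linear sequence: 5 steps (3 → 5 → 6 → 9 → 12 → 13; steps 2 to 6).

**Steps most likely to fail**

Step 5 (proposed new method). The process at risk is face selection at the farnesal carbonyl during oxidative cyclisation. Behind it lie leakage to the 2'Z isomer, direct aryl transfer to the aldehyde and oligomerisation of the diene. An epoxidation-based kinetic resolution is not planned as a remedy, because the C7' methyl cis to the carbinol carbon puts 12 among the allylic alcohols that such resolutions discriminate least well. The fallback uses known chemistry and moves the stereocentre out of the C–C bond-forming event. It sets out from 2, 9 and 10 and comes back at 12. The three components would be coupled in the established racemic manner, with Ni(cod)2 and an achiral ligand such as PPh3 or the carbene IPr, to give via the racemic borate monoester F1 the racemic alcohol F2. Dess–Martin periodinane buffered with NaHCO3 would oxidise F2 to the dienone F3, which is used at once so that the 2' alkene does not drift into conjugation. Corey–Bakshi–Shibata reduction of F3 with (R)-2-methyl-CBS-oxazaborolidine and catecholborane in toluene at −78 °C, the alkenyl arm acting as the large group, should then deliver the 5'S alcohol 12.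

Step 4. The process at risk is oxygen-to-carbon silyl migration or protonation of the ortho-silyloxy aryllithium before it is borylated, and protodeboronation of the electron-rich boronic acid on work-up. The fallback avoids any aryl anion. It sets out from 6 and comes back at 9. Miyaura borylation of 6 (B2pin2, PdCl2(dppf), KOAc, dioxane, 85 °C) should give the pinacol boronate F4. Its pinacol ester would be cleaved with NaIO4 and NH4OAc in acetone/water, near-neutral conditions that leave the aryl silyl ethers in place, to give boronic acid 9.

Step 6. The process at risk is air oxidation of the liberated hydroquinone to the quinone during desilylation and chromatography, with base- or acid-triggered reactions of the ortho allylic chain as a secondary danger. The fallback stops protecting the hydroquinone from oxidation and purifies at the quinone level instead. It sets out from 12 and comes back at 13. The desilylation would be run as before, but the crude product would be oxidised at once with Ag2O in Et2O to the quinone F5, which tolerates air and silica gel. After chromatography, F5 would be reduced with aqueous Na2S2O4 in Et2O under argon, and the organic layer dried and concentrated to give 13 without chromatography of the hydroquinone.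

**Further compounds**

F1 | step 5 | racemic O-dihydroxyboryl (borate monoester) derivative of F2 | CC(C)=CCC/C(C)=C/CC/C(C)=C/C(OB(O)O)C/C(C)=C/Cc1cc(O[Si](C)(C)C(C)(C)C)cc(C)c1O[Si](C)(C)C(C)(C)C
F2 | step 5 | racemic (2E,6E,10E)-1-[2,5-bis(tert-butyldimethylsilyloxy)-3-methylphenyl]-3,7,11,15-tetramethylhexadeca-2,6,10,14-tetraen-5-ol | CC(C)=CCC/C(C)=C/CC/C(C)=C/C(O)C/C(C)=C/Cc1cc(O[Si](C)(C)C(C)(C)C)cc(C)c1O[Si](C)(C)C(C)(C)C
F3 | step 5 | (2E,6E,10E)-1-[2,5-bis(tert-butyldimethylsilyloxy)-3-methylphenyl]-3,7,11,15-tetramethylhexadeca-2,6,10,14-tetraen-5-one | CC(C)=CCC/C(C)=C/CC/C(C)=C/C(=O)C/C(C)=C/Cc1cc(O[Si](C)(C)C(C)(C)C)cc(C)c1O[Si](C)(C)C(C)(C)C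
F4 | step 4 | 2-[2,5-bis(tert-butyldimethylsilyloxy)-3-methylphenyl]-4,4,5,5-tetramethyl-1,3,2-dioxaborolane | Cc1cc(O[Si](C)(C)C(C)(C)C)cc(B2OC(C)(C)C(C)(C)O2)c1O[Si](C)(C)C(C)(C)C
F5 | step 6 | 2-[(2E,5S,6E,10E)-5-hydroxy-3,7,11,15-tetramethylhexadeca-2,6,10,14-tetraen-1-yl]-6-methyl-1,4-benzoquinone | CC(C)=CCC/C(C)=C/CC/C(C)=C/[C@@H](O)C/C(C)=C/CC1=CC(=O)C=C(C)C1=O
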